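**Retrosynthetic overview**
1. The last bond, CH2–C(triketone ring), is made by an iridium-catalysed hydrogen-borrowing C–H alkylation of isovalerylfilicinic acid with a decalin carbinol (new reaction, last step).
2. The carbinol (a diol) comes from an octalin ester by epoxidation anti to the angular methyl and LiAlH4 reduction (tertiary alcohol and CH2OH together).
3. Rings A and B of the decalin close together in one intramolecular Diels–Alder reaction of an acyclic E,E-trienoate; one stereocentre steers the three new ones.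
4. The trienoate is joined by a Pd-catalysed Negishi sp3–sp2 coupling (alkylzinc + E-enol triflate of methyl acetoacetate); the diene comes from two Wittig reactions and the steering stereocentre from a Rh-catalysed asymmetric 1,4-addition of isopropenyl to 5,6-dihydro-2H-pyran-2-one.
5. The triketone ring is made in its own branch from a benzene ring (resorcinol, Ir-catalysed C–H borylation/oxidation, acylation, dearomatising gem-dimethylation); ring order: trione ring in its branch, then decalin rings A and B at once, no ring formed after the union.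

Assumption: the enolised triketone is written throughout as the tautomer of the target SMILES; other tautomers are the same compound. Locants in the Why lines are those of the product names.

Step 1
Reactants: 1 5,6-dihydro-2H-pyran-2-one; 2 potassium trifluoro(prop-1-en-2-yl)borate
Product: 3 (4S)-4-(prop-1-en-2-yl)oxan-2-one
Conditions: [RhCl(cod)]2 (1.5 mol %), (S)-BINAP (3.3 mol %), Et3N, dioxane/H2O 10:1, 80 °C
Reagents that add atoms: none
Why: Rhodium-catalysed asymmetric 1,4-addition (Hayashi–Miyaura type) of the alkenyl group to the unsaturated lactone, in which the (S)-BINAP–rhodium alkenyl species selects one enantioface and sets C4 as S (the enantiomeric ligand would give the antipode).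

Step 2
Reactants: 3 (4S)-4-(prop-1-en-2-yl)oxan-2-one
Product: 4 (4S)-4-(prop-1-en-2-yl)oxan-2-ol (lactol; both anomers)
Conditions: i-Bu2AlH (1.1 equiv), CH2Cl2, −78 °C
Reagents that add atoms: none
Why: Partial hydride reduction of a lactone stops at the lactol because the aluminium acetal is stable at −78 °C; the stereocentre is not touched.

Step 3
Reactants: 4 (4S)-4-(prop-1-en-2-yl)oxan-2-ol
Product: 5 (2E,5R)-7-hydroxy-2-methyl-5-(prop-1-en-2-yl)hept-2-enal
Conditions: 2-(triphenylphosphoranylidene)propanal (1.3 equiv), toluene, 90 °C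
Reagents that add atoms: 2-(triphenylphosphoranylidene)propanal, CC(C=O)=P(c1ccccc1)(c1ccccc1)c1ccccc1
Why: Wittig olefination of the lactol through its open hydroxy-aldehyde form, where the stabilised ylide gives the E-trisubstituted enal and no base is present to trigger oxa-Michael closure.

Step 4
Reactants: 5 (2E,5R)-7-hydroxy-2-methyl-5-(prop-1-en-2-yl)hept-2-enal
Product: 6 (2E,5R)-7-iodo-2-methyl-5-(prop-1-en-2-yl)hept-2-enal
Conditions: PPh3, I2, imidazole, CH2Cl2, 0 °C
Reagents that add atoms: iodine, II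
Why: Appel iodination of the primary alcohol (SN2 on the alkoxyphosphonium ion), done before the methylenation so that no alkoxide can add to the enal.

Step 5
Reactants: 6 (2E,5R)-7-iodo-2-methyl-5-(prop-1-en-2-yl)hept-2-enal
Product: 7 (3E,6R)-8-iodo-3-methyl-6-(prop-1-en-2-yl)octa-1,3-diene
Conditions: Ph3PCH3Br, KN(SiMe3)2, THF, −78 to 0 °C
Reagents that add atoms: methyltriphenylphosphonium bromide, C[P+](c1ccccc1)(c1ccccc1)c1ccccc1.[Br-]
Why: Wittig methylenation of the enal gives the E-1,3-diene with the trisubstituted alkene geometry kept, since carbonyl addition is far faster than alkylation of the ylide by the iodide at low temperature.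

Step 6
Reactants: 8 methyl 3-oxobutanoate
Product: 9 methyl (2E)-3-[(trifluoromethanesulfonyl)oxy]but-2-enoate
Conditions: Tf2O, aq Me4NOH, hexane, 5 °C
Reagents that add atoms: trifluoromethanesulfonic anhydride, FC(F)(F)S(=O)(=O)OS(=O)(=O)C(F)(F)F
Why: O-triflation of the non-chelated tetramethylammonium enolate gives the E-enol triflate (TfO trans to CO2Me), the geometry needed for the dienophile.

Step 7
Reactants: 7 (3E,6R)-8-iodo-3-methyl-6-(prop-1-en-2-yl)octa-1,3-diene; 9 methyl (2E)-3-[(trifluoromethanesulfonyl)oxy]but-2-enoate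
Product: 11 methyl (2E,6S,8E)-3,9-dimethyl-6-(prop-1-en-2-yl)undeca-2,8,10-trienoate, via alkylzinc iodide 10 (not isolated)
Conditions: Zn dust (activated with BrCH2CH2Br and Me3SiCl), LiCl, THF, 35 °C; then 9, PdCl2(dppf) (5 mol %), THF, 45 °C
Reagents that add atoms: none
Why: Direct zinc insertion into the primary C–I bond followed by Negishi cross-coupling with the activated enol triflate forms the C3–C4 bond with retention of the E geometry and without touching the ester, the diene or the stereocentre.

Step 8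
Reactants: 11 methyl (2E,6S,8E)-3,9-dimethyl-6-(prop-1-en-2-yl)undeca-2,8,10-trienoate
Product: 12 methyl (1S,4aR,6S,8aS)-4,8a-dimethyl-6-(prop-1-en-2-yl)-1,2,4a,5,6,7,8,8a-octahydronaphthalene-1-carboxylate
Conditions: BHT (5 mol %), toluene (0.01 M), 190 °C, sealed tube
Reagents that add atoms: none
Why: Thermal intramolecular Diels–Alder reaction of a 1,7,9-decatriene through the transition state with a chair-like tether, equatorial isopropenyl and endo ester gives the trans-fused octalin, so the E-enoate places CO2Me at C1 cis to the C8a methyl, the E-diene fixes C4a, and C6 (from step 1) controls C1, C4a and C8a.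

Step 9
Reactants: 12 methyl (1S,4aR,6S,8aS)-4,8a-dimethyl-6-(prop-1-en-2-yl)-1,2,4a,5,6,7,8,8a-octahydronaphthalene-1-carboxylate
Product: 13 methyl (1S,3S,4R,4aS,6S,8aS)-3,4-epoxy-4,8a-dimethyl-6-(prop-1-en-2-yl)decahydronaphthalene-1-carboxylate (oxygen on the face opposite the C8a methyl)
Conditions: mCPBA (1.05 equiv), NaHCO3, CH2Cl2, −20 to 0 °C
Reagents that add atoms: 3-chloroperoxybenzoic acid, OOC(=O)c1cccc(Cl)c1
Why: Prilezhaev epoxidation takes the electron-richer trisubstituted ring alkene in preference to the 1,1-disubstituted isopropenyl group and attacks anti to the axial C8a methyl, which fixes the later C–O configuration at C4.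

Step 10
Reactants: 13 methyl (1S,3S,4R,4aS,6S,8aS)-3,4-epoxy-4,8a-dimethyl-6-(prop-1-en-2-yl)decahydronaphthalene-1-carboxylate
Product: 15 (1S,4S,4aR,7S,8aS)-4-(hydroxymethyl)-1,4a-dimethyl-7-(prop-1-en-2-yl)decahydronaphthalen-1-ol, via epoxy alcohol 14 (not isolated)
Conditions: LiAlH4 (4 equiv), THF, 0 °C then reflux; H2O, aq NaOH
Reagents that add atoms: none
Why: LiAlH4 reduces the ester to CH2OH and opens the trisubstituted epoxide by SN2 hydride attack at the less substituted C3, so the C–O bond at the methyl-bearing carbon keeps its configuration and the equatorial tertiary alcohol with axial methyl results.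

Step 11
Reactants: 16 benzene-1,3-diol
Product: 18 1,3-dimethoxybenzene, via 3-methoxyphenol 17 (not isolated)
Conditions: MeI (2.5 equiv), K2CO3, acetone, reflux
Reagents that add atoms: iodomethane, CI
Why: Williamson O-methylation of both phenols.

Step 12
Reactants: 18 1,3-dimethoxybenzene
Product: 20 3,5-dimethoxyphenol, via arylboronate 19 (not isolated)
Conditions: pinacolborane (HBpin, 1.5 equiv), [Ir(OMe)(cod)]2 (1 mol %), dtbpy (2 mol %), THF, 80 °C; then KHSO5 (as Oxone), acetone/H2O, 20 °C
Reagents that add atoms: potassium peroxymonosulfate, [K+].[O-]S(=O)(=O)OO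
Why: Iridium-catalysed aromatic C–H borylation is sterically controlled and takes the only C–H not ortho to a methoxy group (C5), and the C–B bond is then oxidised to C–OH in the same pot.

Step 13
Reactants: 20 3,5-dimethoxyphenol
Product: 21 benzene-1,3,5-triol
Conditions: BBr3 (4 equiv), CH2Cl2, −78 to 20 °C; then H2O
Reagents that add atoms: none
Why: Lewis-acid cleavage of both aryl methyl ethers by BBr3.

Step 14
Reactants: 21 benzene-1,3,5-triol; 22 3-methylbutanoyl chloride
Product: 23 3-methyl-1-(2,4,6-trihydroxyphenyl)butan-1-one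
Conditions: AlCl3 (3.5 equiv), PhNO2/CH2Cl2, 0 to 45 °C; aq HCl
Reagents that add atoms: none
Why: Friedel–Crafts C-acylation of the electron-rich arene, where all three ring positions are equivalent and the first acyl group deactivates the ring against a second.

Step 15
Reactants: 23 3-methyl-1-(2,4,6-trihydroxyphenyl)butan-1-one
Product: 25 3,5-dihydroxy-6,6-dimethyl-2-(3-methylbutanoyl)cyclohexa-2,4-dien-1-one (isovalerylfilicinic acid), via monomethyl ketone 24 (not isolated)
Conditions: NaOMe (3.2 equiv), MeI (2.3 equiv), MeOH, 0 to 25 °C; aq HCl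
Reagents that add atoms: iodomethane, CI
Why: Dearomatising double C-methylation of the acylphloroglucinol polyanion at one ring carbon gives the gem-dimethyl triketone as its enol; yields are modest and under- and over-methylated by-products are removed by chromatography.

Step 16
Reactants: 15 (1S,4S,4aR,7S,8aS)-4-(hydroxymethyl)-1,4a-dimethyl-7-(prop-1-en-2-yl)decahydronaphthalen-1-ol; 25 3,5-dihydroxy-6,6-dimethyl-2-(3-methylbutanoyl)cyclohexa-2,4-dien-1-one
Product: 28 3,5-dihydroxy-4-{[(1R,4S,4aS,6S,8aR)-4-hydroxy-4,8a-dimethyl-6-(prop-1-en-2-yl)decahydronaphthalen-1-yl]methyl}-6,6-dimethyl-2-(3-methylbutanoyl)cyclohexa-2,4-dien-1-one (CNP0490948.1), via aldehyde 26 (not isolated), via alkylidene trione 27 (not isolated)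
Conditions: [Cp*IrCl2]2 (2.5 mol %), Cs2CO3 (10 mol %), 25 (1.5 equiv), toluene, 115 °C, sealed tube, argon
Reagents that add atoms: none
Why: Proposed new method: iridium-catalysed hydrogen-borrowing C–H alkylation of an acylfilicinic acid with a hindered primary alcohol, in which the iridium catalyst dehydrogenates the CH2OH of 15 to aldehyde 26 and keeps the hydrogen as an iridium hydride, the strongly C–H acidic trione 25 condenses with 26 (Knoevenagel) to the alkylidene trione 27, and the hydride is returned by 1,4-reduction of 27 to give 28 with water as the only by-product; the tertiary alcohol has no carbinol hydrogen and the unactivated isopropenyl group is a poor hydride acceptor, C1 of the decalin can epimerise at the stage of 26 or 27 but the equatorial, desired configuration is the thermodynamic one; the closest known reaction type is the iridium-catalysed borrowing-hydrogen C-alkylation of barbituric acids and related cyclic 1,3-dicarbonyl compounds with simple alcohols, not yet shown for filicinic-type triketones or for branched terpenoid carbinols.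

**Compound list**
1 | 5,6-dihydro-2H-pyran-2-one | O=C1C=CCCO1 | starting material
2 | potassium trifluoro(prop-1-en-2-yl)borate | CC(=C)[B-](F)(F)F.[K+] | starting material
3 | (4S)-4-(prop-1-en-2-yl)oxan-2-one | C=C(C)[C@H]1CCOC(=O)C1 | intermediate
4 | (4S)-4-(prop-1-en-2-yl)oxan-2-ol (both anomers) | C=C(C)[C@H]1CCOC(O)C1 | intermediate
5 | (2E,5R)-7-hydroxy-2-methyl-5-(prop-1-en-2-yl)hept-2-enal | C=C(C)[C@@H](CCO)C/C=C(\C)C=O | intermediate
6 | (2E,5R)-7-iodo-2-methyl-5-(prop-1-en-2-yl)hept-2-enal | C=C(C)[C@@H](CCI)C/C=C(\C)C=O | intermediate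
7 | (3E,6R)-8-iodo-3-methyl-6-(prop-1-en-2-yl)octa-1,3-diene | C=C(C)[C@@H](CCI)C/C=C(\C)C=C | intermediate
8 | methyl 3-oxobutanoate | CC(=O)CC(=O)OC | starting material
9 | methyl (2E)-3-[(trifluoromethanesulfonyl)oxy]but-2-enoate | COC(=O)/C=C(\C)OS(=O)(=O)C(F)(F)F | intermediate
10 | iodo[(3R,5E)-6-methyl-3-(prop-1-en-2-yl)octa-5,7-dien-1-yl]zinc | C=C(C)[C@@H](CC[Zn]I)C/C=C(\C)C=C | intermediate
11 | methyl (2E,6S,8E)-3,9-dimethyl-6-(prop-1-en-2-yl)undeca-2,8,10-trienoate | COC(=O)/C=C(\C)CC[C@H](C(C)=C)C/C=C(\C)C=C | intermediate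
12 | methyl (1S,4aR,6S,8aS)-4,8a-dimethyl-6-(prop-1-en-2-yl)-1,2,4a,5,6,7,8,8a-octahydronaphthalene-1-carboxylate | C=C(C)[C@H]1CC[C@]2(C)[C@@H](C(=O)OC)CC=C(C)[C@H]2C1 | intermediate
13 | methyl (1S,3S,4R,4aS,6S,8aS)-3,4-epoxy-4,8a-dimethyl-6-(prop-1-en-2-yl)decahydronaphthalene-1-carboxylate | C=C(C)[C@H]1CC[C@]2(C)[C@@H](C(=O)OC)C[C@@H]3O[C@]3(C)[C@H]2C1 | intermediate
14 | [(1S,3S,4R,4aS,6S,8aR)-3,4-epoxy-4,8a-dimethyl-6-(prop-1-en-2-yl)decahydronaphthalen-1-yl]methanol | C=C(C)[C@H]1CC[C@]2(C)[C@@H](CO)C[C@@H]3O[C@]3(C)[C@H]2C1 | intermediate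
15 | (1S,4S,4aR,7S,8aS)-4-(hydroxymethyl)-1,4a-dimethyl-7-(prop-1-en-2-yl)decahydronaphthalen-1-ol | C=C(C)[C@H]1CC[C@]2(C)[C@@H](CO)CC[C@](C)(O)[C@H]2C1 | intermediate
16 | benzene-1,3-diol | Oc1cccc(O)c1 | starting material
17 | 3-methoxyphenol | COc1cccc(O)c1 | intermediate
18 | 1,3-dimethoxybenzene | COc1cccc(OC)c1 | intermediate
19 | 2-(3,5-dimethoxyphenyl)-4,4,5,5-tetramethyl-1,3,2-dioxaborolane | COc1cc(OC)cc(c1)B1OC(C)(C)C(C)(C)O1 | intermediate
20 | 3,5-dimethoxyphenol | COc1cc(O)cc(OC)c1 | intermediate
21 | benzene-1,3,5-triol | Oc1cc(O)cc(O)c1 | intermediate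
22 | 3-methylbutanoyl chloride | CC(C)CC(Cl)=O | starting material
23 | 3-methyl-1-(2,4,6-trihydroxyphenyl)butan-1-one | CC(C)CC(=O)c1c(O)cc(O)cc1O | intermediate
24 | 3-methyl-1-(2,4,6-trihydroxy-3-methylphenyl)butan-1-one | CC(C)CC(=O)c1c(O)cc(O)c(C)c1O | intermediate
25 | 3,5-dihydroxy-6,6-dimethyl-2-(3-methylbutanoyl)cyclohexa-2,4-dien-1-one | CC(C)CC(=O)C1=C(O)C=C(O)C(C)(C)C1=O | intermediate
26 | (1S,4S,4aS,6S,8aS)-4-hydroxy-4,8a-dimethyl-6-(prop-1-en-2-yl)decahydronaphthalene-1-carbaldehyde | C=C(C)[C@H]1CC[C@]2(C)[C@@H](C=O)CC[C@](C)(O)[C@H]2C1 | intermediate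
27 | 3-hydroxy-6-{[(1R,4S,4aS,6S,8aR)-4-hydroxy-4,8a-dimethyl-6-(prop-1-en-2-yl)decahydronaphthalen-1-yl]methylidene}-4,4-dimethyl-2-(3-methylbutanoyl)cyclohex-2-ene-1,5-dione | C=C(C)[C@H]1CC[C@]2(C)[C@@H](C=C3C(=O)C(C)(C)C(O)=C(C(=O)CC(C)C)C3=O)CC[C@](C)(O)[C@H]2C1 | intermediate
28 | 3,5-dihydroxy-4-{[(1R,4S,4aS,6S,8aR)-4-hydroxy-4,8a-dimethyl-6-(prop-1-en-2-yl)decahydronaphthalen-1-yl]methyl}-6,6-dimethyl-2-(3-methylbutanoyl)cyclohexa-2,4-dien-1-one | C=C(C)[C@H]1CC[C@]2(C)[C@@H](CC3=C(O)C(C)(C)C(=O)C(C(=O)CC(C)C)=C3O)CC[C@](C)(O)[C@H]2C1 | target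

**Step count and risks**

Total step count: 16. Longest linear sequence: 10 steps (steps 1 to 5, 7 to 10 and 16); step 6 and steps 11 to 15 are side branches that converge on it.

The three steps most likely to fail are 16, 8 and 7.

The iridium-catalysed alkylation (step 16) is untested. Risks:
- the chelating triketonate may bind the catalyst;
- the alkylidene trione 27 may be trapped by a second molecule of 25 or by the isopropenyl group of another molecule (hetero-Diels–Alder) before the hydride returns;
- the iridium hydride may isomerise the isopropenyl group.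

The fallback uses known chemistry and sets out from 15. Dess–Martin periodinane (NaHCO3, CH2Cl2, 0 °C) oxidises only the primary alcohol and gives aldehyde 26, now isolated. An organocatalytic three-component reductive alkylation (26, 25, Hantzsch ester, L-proline 20 mol %, CH2Cl2, 25 °C; Knoevenagel condensation to 27, then transfer hydrogenation) gives 28, where it rejoins the route. It makes no compound outside the list, entered as none F0.

The thermal Diels–Alder reaction (step 8) uses a β,β-disubstituted enoate, a sluggish dienophile. It may need long heating, and may give cis-fused or axial-isopropenyl isomers or polymer. The fallback sets out from 11 and switches to an aldehyde activated by a Lewis acid: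
- i-Bu2AlH (2.2 equiv, CH2Cl2, −78 °C) gives (2E,6S,8E)-3,9-dimethyl-6-(prop-1-en-2-yl)undeca-2,8,10-trien-1-ol F2.
- MnO2 (CH2Cl2, 20 °C) gives (2E,6S,8E)-3,9-dimethyl-6-(prop-1-en-2-yl)undeca-2,8,10-trienal F3.
- Me2AlCl (1.1 equiv, CH2Cl2, −78 °C) closes both rings to (1S,4aR,6S,8aS)-4,8a-dimethyl-6-(prop-1-en-2-yl)-1,2,4a,5,6,7,8,8a-octahydronaphthalene-1-carbaldehyde F4.
- NaBH4 (MeOH, 0 °C) gives [(1S,4aR,6S,8aS)-4,8a-dimethyl-6-(prop-1-en-2-yl)-1,2,4a,5,6,7,8,8a-octahydronaphthalen-1-yl]methanol F5.
- mCPBA (NaHCO3, CH2Cl2, −20 °C) gives epoxy alcohol 14, here isolated, where the route is rejoined; LiAlH4 as in step 10 then gives 15.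

In the Negishi coupling (step 7) the carbon–zinc centre sits five atoms from a diene, so radical or anionic ring closure during zinc insertion, or β-hydride elimination at palladium, could erode the yield. The fallback sets out from 7 and avoids any organometallic at that carbon. SN2 displacement with LiC≡CH·H2NCH2CH2NH2 (DMSO, 20 °C) gives (3E,6S)-3-methyl-6-(prop-1-en-2-yl)deca-1,3-dien-9-yne F1. Zirconium-catalysed syn-carboalumination (Me3Al 2.5 equiv, Cp2ZrCl2 25 mol %, CH2Cl2, 0 to 20 °C) followed by ClCO2Me gives the E-enoate 11, where it rejoins the route.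

Further compounds
F1 | step 7 | (3E,6S)-3-methyl-6-(prop-1-en-2-yl)deca-1,3-dien-9-yne | C#CCC[C@H](C(C)=C)C/C=C(\C)C=C
F2 | step 8 | (2E,6S,8E)-3,9-dimethyl-6-(prop-1-en-2-yl)undeca-2,8,10-trien-1-ol | OC/C=C(\C)CC[C@H](C(C)=C)C/C=C(\C)C=C
F3 | step 8 | (2E,6S,8E)-3,9-dimethyl-6-(prop-1-en-2-yl)undeca-2,8,10-trienal | O=C/C=C(\C)CC[C@H](C(C)=C)C/C=C(\C)C=C
F4 | step 8 | (1S,4aR,6S,8aS)-4,8a-dimethyl-6-(prop-1-en-2-yl)-1,2,4a,5,6,7,8,8a-octahydronaphthalene-1-carbaldehyde | C=C(C)[C@H]1CC[C@]2(C)[C@@H](C=O)CC=C(C)[C@H]2C1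
F5 | step 8 | [(1S,4aR,6S,8aS)-4,8a-dimethyl-6-(prop-1-en-2-yl)-1,2,4a,5,6,7,8,8a-octahydronaphthalen-1-yl]methanol | C=C(C)[C@H]1CC[C@]2(C)[C@@H](CO)CC=C(C)[C@H]2C1
F0 | step 16 | none | none
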